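**Retrosynthetic overview**

1. The strategy rests on the benzoate ring: C2 and C3 carry oxygen, while C4, C5 and C6 carry only hydrogen. The ring is therefore built saturated, as a cyclohexane-1,2-dione equivalent (C2 ketone, C3 as a 1,3-dithiane) with a phenylsulfonyl group on C5; loss of benzenesulfinic acid and enolisation then give the catechol without an oxidant.
2. Ring bonds C5–C6 (Michael) and C1–C2 (Dieckmann) are cut together, giving fatty acrylate 6 and sulfonyl dithiane ester 9. This annulation forms the only ring of the target.
3. Ester 9 comes from dithiane ester 7 and phenyl vinyl sulfone 8. Acrylate 6 comes from alcohol 4 (copper-catalysed coupling of 1 with the Grignard reagent of 2) and acryloyl chloride 5.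
4. End game: the dithioacetal is hydrolysed with Hg(ClO4)2 rather than N-bromosuccinimide, which would brominate C1 of the enolised β-keto ester; DBU then aromatises the ring.

Key step: step 4

Remark on the chemistry: compounds 12, 13 and 14 are carried as mixtures of diastereomers and keto/enol tautomers. This is of no consequence, because every stereogenic ring carbon becomes sp2 and the target has no stereocentre.

**Route**

Step 1
Reactants: 1 12-bromododecan-1-ol; 2 1-bromo-4-methylpentane
Product: 4 16-methylheptadecan-1-ol, via 4-methylpentylmagnesium bromide 3 (not isolated)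
Conditions: 2 (2.5 equiv), Mg turnings, THF, 40 °C; then added to 1 and Li2CuCl4 (3 mol %), THF, −20 °C → rt; aq. NH4Cl
Reagents that add atoms: none
Why: Kochi-type copper-catalysed sp3–sp3 cross-coupling of a primary alkyl Grignard reagent with a primary alkyl bromide; the first equivalent of 3 converts the hydroxyl group into its inert bromomagnesium alkoxide and the second couples at the C–Br carbon.

Step 2
Reactants: 4 16-methylheptadecan-1-ol; 5 acryloyl chloride
Product: 6 16-methylheptadecyl acrylate
Conditions: Et3N, CH2Cl2, 0 °C → rt (trace of BHT as inhibitor)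
Reagents that add atoms: none
Why: Acylation of an unhindered primary alcohol by an acid chloride (nucleophilic acyl substitution), with Et3N taking up the HCl; the cold, inhibited medium keeps the acrylate from polymerising.

Step 3
Reactants: 7 ethyl 1,3-dithiane-2-carboxylate; 8 phenyl vinyl sulfone
Product: 9 ethyl 2-[2-(phenylsulfonyl)ethyl]-1,3-dithiane-2-carboxylate
Conditions: KOtBu (10 mol %), THF, 0 °C → rt (7 and base premixed, 8 added last)
Reagents that add atoms: none
Why: Base-catalysed Michael addition of the doubly sulfur-stabilised ester enolate to a vinyl sulfone; the α-sulfonyl carbanion formed is far more basic than the enolate of 7 and is protonated by the next molecule of 7, so catalytic base carries the chain, and the quaternary dithiane carbon rules out a second addition.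

Step 4
Reactants: 9 ethyl 2-[2-(phenylsulfonyl)ethyl]-1,3-dithiane-2-carboxylate; 6 16-methylheptadecyl acrylate
Product: 12 16-methylheptadecyl 7-oxo-10-(phenylsulfonyl)-1,5-dithiaspiro[5.5]undecane-8-carboxylate, via lithiated sulfone 10 (not isolated), via acyclic lithium ester enolate 11 (not isolated)
Conditions: LiN(iPr)2 (LDA, commercial solution, 1.05 equiv), THF, −78 °C, 30 min; 6 in THF added slowly over 1 h at −78 °C; then → 0 °C; aq. NH4Cl
Reagents that add atoms: none
Why: LiN(iPr)2 removes the proton next to the sulfonyl group of 9 (its ester has no α-hydrogen), carbanion 10 adds 1,4 to acrylate 6 to form ring bond C5–C6, and ester enolate 11 attacks the ethyl ester to form ring bond C1–C2 with loss of ethoxide. The closest known reaction type is the Michael–Dieckmann (Hauser–Kraus type) anionic [4+2] annulation of sulfone-stabilised carbanions bearing a γ-ester with acrylates. The six-membered carbocycle closes by 6-exo-trig Dieckmann acylation, and the LiOEt released converts the acidic β-keto ester into its enolate, which makes the closure irreversible. The new stereocentres at ring C1 and C5 (C8 and C10 of the spirocycle) are not controlled and need not be, since both become sp2 in step 6. The step needs Michael addition of 10 to outpace both acrylate oligomerisation through 11 and retro-Michael loss of the dithiane ester enolate from 10; slow addition of 6 at −78 °C keeps the acrylate concentration low and the carbanion cold, while the substitution pattern of the ring follows from connectivity alone.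

Step 5
Reactants: 12 16-methylheptadecyl 7-oxo-10-(phenylsulfonyl)-1,5-dithiaspiro[5.5]undecane-8-carboxylate
Product: 13 16-methylheptadecyl 2,3-dioxo-5-(phenylsulfonyl)cyclohexane-1-carboxylate
Conditions: Hg(ClO4)2·3H2O (2.2 equiv), CaCO3, THF–H2O (5:1), 0 °C → rt; filtration through Celite; crude product used directly
Reagents that add atoms: water, O
Why: Thiophilic hydrolysis of the dithioacetal by divalent mercury (sulfur complexation, ring opening to the thionium ion, addition of water, collapse of the hemithioacetal) with CaCO3 buffering the acid; a non-oxidising, non-halogenating reagent is chosen because the enolised β-keto ester position C1 and any arene formed early would be attacked by N-halosuccinimides.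

Step 6
Reactants: 13 16-methylheptadecyl 2,3-dioxo-5-(phenylsulfonyl)cyclohexane-1-carboxylate
Product: 15 gentiside D (16-methylheptadecyl 2,3-dihydroxybenzoate), via cyclohexenedione 14 (not isolated)
Conditions: DBU (3 equiv), degassed THF, 0 °C → rt, argon; then 1 M HCl
Reagents that add atoms: none
Why: E1cB β-elimination of benzenesulfinate from C5 through the enolate of the C3 ketone (C4–H) gives ene-dione 14, whose two keto groups enolise towards C1 and C6 to give the aromatic catechol; aromatisation drives the sequence and exclusion of oxygen protects the catecholate.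

**Compound list**

1 | 12-bromododecan-1-ol | OCCCCCCCCCCCCBr | starting material
2 | 1-bromo-4-methylpentane | CC(C)CCCBr | starting material
3 | 4-methylpentylmagnesium bromide | CC(C)CCC[Mg]Br | intermediate
4 | 16-methylheptadecan-1-ol | CC(C)CCCCCCCCCCCCCCCO | intermediate
5 | acryloyl chloride | C=CC(=O)Cl | starting material
6 | 16-methylheptadecyl acrylate | CC(C)CCCCCCCCCCCCCCCOC(=O)C=C | intermediate
7 | ethyl 1,3-dithiane-2-carboxylate | CCOC(=O)C1SCCCS1 | starting material
8 | phenyl vinyl sulfone | C=CS(=O)(=O)c1ccccc1 | starting material
9 | ethyl 2-[2-(phenylsulfonyl)ethyl]-1,3-dithiane-2-carboxylate | CCOC(=O)C1(CCS(=O)(=O)c2ccccc2)SCCCS1 | intermediate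
10 | lithium salt of 9 deprotonated at the carbon bearing the sulfonyl group (lithiated sulfone) | CCOC(=O)C1(C[CH-]S(=O)(=O)c2ccccc2)SCCCS1.[Li+] | intermediate
11 | lithium ester enolate of ethyl 2-[5-(16-methylheptadecyloxy)-5-oxo-2-(phenylsulfonyl)pentyl]-1,3-dithiane-2-carboxylate (open-chain Michael adduct) | CCOC(=O)C1(CC(CC=C([O-])OCCCCCCCCCCCCCCCC(C)C)S(=O)(=O)c2ccccc2)SCCCS1.[Li+] | intermediate
12 | 16-methylheptadecyl 7-oxo-10-(phenylsulfonyl)-1,5-dithiaspiro[5.5]undecane-8-carboxylate (diastereomer mixture) | CC(C)CCCCCCCCCCCCCCCOC(=O)C1CC(S(=O)(=O)c2ccccc2)CC2(SCCCS2)C1=O | intermediate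
13 | 16-methylheptadecyl 2,3-dioxo-5-(phenylsulfonyl)cyclohexane-1-carboxylate (diastereomer and tautomer mixture) | CC(C)CCCCCCCCCCCCCCCOC(=O)C1CC(S(=O)(=O)c2ccccc2)CC(=O)C1=O | intermediate
14 | 16-methylheptadecyl 2,3-dioxocyclohex-4-ene-1-carboxylate | CC(C)CCCCCCCCCCCCCCCOC(=O)C1CC=CC(=O)C1=O | intermediate
15 | gentiside D, 16-methylheptadecyl 2,3-dihydroxybenzoate | CC(C)CCCCCCCCCCCCCCCOC(=O)c1cccc(O)c1O | target

**Step count and risk**

Total step count: 6. Longest linear sequence: 5 steps (steps 1, 2, 4, 5, 6).

Steps most likely to fail:

Step 4. The enolate 11 may add to further acrylate before it acylates the hindered ethyl ester, and the carbanion 10 may fragment by retro-Michael reaction if it warms. The fallback separates the two bond formations. It sets out from 9 and 6: the carbanion is formed and the acrylate added at −78 °C as before, but the mixture is quenched cold with acetic acid. The open-chain diester ethyl 2-[5-(16-methylheptadecyloxy)-5-oxo-2-(phenylsulfonyl)pentyl]-1,3-dithiane-2-carboxylate F1 is isolated. It is then closed in a separate, thermodynamically driven Dieckmann condensation (KOtBu, THF, 0 °C → rt), where no acrylate is present and deprotonation of the β-keto ester pulls the equilibrium. The fallback comes back to the route at 12.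

Step 5. Thiophilic hydrolysis may stall, because the thionium ion next to the C2 carbonyl is destabilised, and sulfinate may be lost early so that an arene forms in the presence of divalent mercury. The fallback sets out from 12 and masks the enol before an oxidative hydrolysis.
- Acetylation (Ac2O, Et3N, DMAP, CH2Cl2) should give the enol acetate 16-methylheptadecyl 7-acetoxy-10-(phenylsulfonyl)-1,5-dithiaspiro[5.5]undec-7-ene-8-carboxylate F2, whose push–pull alkene is inert to bromonium sources.
- N-Bromosuccinimide in aqueous acetone at 0 °C should then unmask the ketone to give 16-methylheptadecyl 2-acetoxy-3-oxo-5-(phenylsulfonyl)cyclohex-1-ene-1-carboxylate F3.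
- DBU in THF should eliminate benzenesulfinate and aromatise to 16-methylheptadecyl 2-acetoxy-3-hydroxybenzoate F4.
- Hydrazine hydrate (N2H4·H2O, THF, 0 °C) should cleave the aryl acetate without touching the fatty ester. The fallback comes back to the route at 15.

Step 6. The catecholate may be oxidised by air under basic conditions, and elimination may stall at the stabilised enolate monoanion of 13. The fallback sets out from 13 and traps the product as it forms. Treatment with Ac2O, Et3N and DMAP in CH2Cl2 should acetylate the enols, allow sulfinate loss from a neutral substrate and give the air-stable 16-methylheptadecyl 2,3-diacetoxybenzoate F5. Both aryl acetates are then removed with hydrazine hydrate (THF, 0 °C, argon), and the fallback comes back to the route at 15.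

**Further compounds**

F1 | step 4 | ethyl 2-[5-(16-methylheptadecyloxy)-5-oxo-2-(phenylsulfonyl)pentyl]-1,3-dithiane-2-carboxylate | CCOC(=O)C1(CC(CCC(=O)OCCCCCCCCCCCCCCCC(C)C)S(=O)(=O)c2ccccc2)SCCCS1
F2 | step 5 | 16-methylheptadecyl 7-acetoxy-10-(phenylsulfonyl)-1,5-dithiaspiro[5.5]undec-7-ene-8-carboxylate | CC(C)CCCCCCCCCCCCCCCOC(=O)C1=C(OC(C)=O)C2(SCCCS2)CC(S(=O)(=O)c2ccccc2)C1
F3 | step 5 | 16-methylheptadecyl 2-acetoxy-3-oxo-5-(phenylsulfonyl)cyclohex-1-ene-1-carboxylate | CC(C)CCCCCCCCCCCCCCCOC(=O)C1=C(OC(C)=O)C(=O)CC(S(=O)(=O)c2ccccc2)C1
F4 | step 5 | 16-methylheptadecyl 2-acetoxy-3-hydroxybenzoate | CC(C)CCCCCCCCCCCCCCCOC(=O)c1cccc(O)c1OC(C)=O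
F5 | step 6 | 16-methylheptadecyl 2,3-diacetoxybenzoate | CC(C)CCCCCCCCCCCCCCCOC(=O)c1cccc(OC(C)=O)c1OC(C)=O
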